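The numbers come from no measurement, and the outcome is calculated.

I started from the green flask, the neighbour with less partner than the violet and ochre flasks, and asked where partner goes.

| setting | green | violet | ochre |
|---|---|---|---|
| starting material | 0.10 M (in portions, 2) | 0.10 M (in portions, 2) | 0.10 M (in portions, 2) |
| partner | 0.0600 M | 0.200 M | 0.600 M |
| initiator | 2.0 mM | 2.0 mM | 2.0 mM |
| time | 8.0 h | 8.0 h | 8.0 h |
| remark | the portions of starting material follow each other after 50 min, the first at the start | the portions of starting material follow each other after 50 min, the first at the start | the portions of starting material follow each other after 50 min, the first at the start |

    initiator → 2 initiating radical (k1 = 9.0 × 10⁻⁴ min⁻¹)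
    starting material + initiating radical ⇌ chain carrier (K2 = 2.2 × 10⁵ L mol⁻¹, k2 = 1.5 × 10⁵ L mol⁻¹ s⁻¹)
    partner + chain carrier → target + initiating radical (k3 = 15000 L mol⁻¹ s⁻¹)
    2 chain carrier → ended chains (k4 = 1.1 × 10⁸ L mol⁻¹ s⁻¹)
    partner + target → over-reaction product (k5 = 0.32 L mol⁻¹ min⁻¹)
    partner → decomposed reagent (k6 = 0.039 min⁻¹)

- percentages count the starting material that a species holds: one ended chains counts as two
- a doubled species enters its step squared and goes two at a time
- "hardly changes" means that all values lie within two and a half points (for a concentration: within two and a half percent of the largest)
- run time (green): 8.0 h

1. amount of target at the end, in percent of the starting material charged for green, violet, ochre, in this order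
2. how that number moves from the first to the last of them (hardly changes / falls, then rises / rises all the way / falls all the way / rises, then falls)

Partner has three exits. It can meet a chain carrier, giving target and returning an initiating radical, it can decay by itself, or it can meet target. At the start there is no target, so I set the third exit aside for the moment. An even contest between the first two would send 0.5 of it each way, and I took that as the zero of my scale. To place the flask on that scale I needed the chain carrier level. Each initiator lost gives two radicals and each ending turn removes two chain carriers, so the twos cancelled in the balance:

[chain carrier] = √(9.0 × 10⁻⁴ min⁻¹ × 2.0 mM / 1.1 × 10⁸ L mol⁻¹ s⁻¹) = 1.65 × 10⁻⁸ M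

κ = 15000 L mol⁻¹ s⁻¹ × [chain carrier] = 0.0149 min⁻¹

φ = κ / (κ + 0.039 min⁻¹) = 27.6 %

Here κ is the pseudo-first-order constant for partner's loss through the chain. I called φ the chain share, the fraction of partner that leaves by the chain and not by decay. It stood below the even split. In the green flask it promised target and over-reaction product together of

φ × 0.0600 M / 0.10 M = 16.6 % of the starting material.

I doubted this at once. Initiator falls during the run, but its half-life of 13 h is far longer than the 0.30 h of partner by decay alone, so I held its level constant. The reverse step might have wasted chain carrier, but it runs at 0.682 s⁻¹ against 900 s⁻¹ for the chain step with partner as charged in the green flask, so I dropped it. Over-reaction did not go away: it takes part of the target and some of the partner, so I put the green flask a little under that figure.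

In the violet flask the same product gave 55.2 %, and I expected target well below it, since target's half-life against partner as charged is 10.8 min, shorter than the 12.9 min of partner by the chain and decay together.

In the ochre flask the product gave 166 %, more than the charge, and that objection overturned the estimate. The chain needs starting material, and at the opening rate I reckoned the first portion to last 5.61 min, shorter than the 50 min wait. Target's half-life against partner as charged in the ochre flask is 3.61 min, far shorter than that wait, so I wrote off most of the first portion's target. Decay by itself leaves 0.0854 M of partner at the second portion, and the chain share of that is 23.6 % of the charge. The chain and over-reaction also take partner during the wait, so I expected a lower figure. I leaned to a row that rose and then fell, but I had no firm violet number.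

The forecast gave 13.3 %, 30 % and 17 %, a row that rises, then falls. For the ochre flask it pictured a wait “while the partner idles and decays”.

The flasks gave 13.4 %, 30.3 % and 15.8 % of target at the end, a row that rises, then falls. Just before the last addition (0.833 h), the ochre flask held starting material at 0 %, target at 2.51 % and over-reaction product at 47.5 % of the starting material charged, and partner at 11.0 % of its own charge. The chain share of that partner came to 18.3 % of the starting material charged. From then to the end, target and over-reaction product together gained 17 percentage points.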